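The readings were generated by integration with constants of no real substance.

**One-step world.** If starting material pairs into target in one reversible step and does nothing else, a flat stretch of target is an equilibrium, and one number describes it. At the bench I would read that number off the plateau and carry it to another charge.

| flask | starting material | temperature | remark | time |
|---|---|---|---|---|
| Saturday's | 0.099 M | 100 °C | the very flask that is asked about, followed so far |  |
| Friday's | 0.20 M | 85 °C | run made earlier |  |
| flask | 0.099 M | 100 °C |  | 40 min |

| Saturday's: time / min | Saturday's: target / % | Friday's: time / min | Friday's: target / % |
|---|---|---|---|
| 3.00 | 9 | 12.0 | 20 |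
| 8.00 | 19 | 25.0 | 31 |
| 15.0 | 23 | 30.0 | 33 |
| 25.0 | 25 | 50.0 | 38 |
| 30.0 | 28 | 60.0 | 38 |

(readings scatter by 1.5 percentage points)

- summer: change nothing and wait 80 min more
- midnight: at 40 min add starting material, 50.0% of the amount charged, then wait 80 min
- dawn: at 40 min take out 90% of the target then present, then wait 80 min
- winter: at 40 min raise the temperature by 20 K, then wait 80 min

- a species is counted by the starting material in it: one target counts as two
- target that was removed still counts
- the earlier runs were read with a standard deviation of 1.5 percentage points
- additions bring no volume worth counting

- target, in percent of the starting material first charged, at 40 min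
- the remedy with the largest gain of target, or "none" below 2 percentage points (summer / midnight / dawn / winter / none)
- target present, with what was taken out counted in, in percent of the starting material first charged, after summer
- target present, with what was taken out counted in, in percent of the starting material first charged, after dawn

**Bench rule.** Let y be the charged share sitting in target and c the charge. Each target holds two starting material, so the rule takes free starting material as the charge less yc. Saturday's last reading gives Q = 2.73 L mol⁻¹, where Q is target concentration over the square of free starting material concentration, the plateau quotient. Friday's last reading, at twice the charge and cooler, gives 2.47 L mol⁻¹, which is 0.260 L mol⁻¹ less than Saturday's 2.73 L mol⁻¹. Friday's Q at Saturday's charge gives 26.5% target, against Saturday's reading of 28%. That gap is near the scatter of 1.5 percentage points. I commit to 27.2% at 40 min.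

**The border.** The readings show target, never starting material, so the free amount is assumed, not read. Saturday's last reading stands at 30.0 min, and the remedies end at 120 min, 4.00 times as late. Neither run has a reading out there, so I name no remedy.

**Forecast and flask.** The forecast, “Both runs level off early”, goes further than I do: 27.5% now, 27.7% after summer, 42% after dawn, best midnight.

The flask gives 26.5% at 40 min, 19.9% after summer and 37.5% after dawn. The best remedy is dawn, with a gain of 11 points.

    2 starting material ⇌ target (K = 3.40 L mol⁻¹, k = 0.00340 L mol⁻¹ s⁻¹, Ea = 83.0 kJ mol⁻¹, ΔH = −29.0 kJ mol⁻¹)
    starting material + target → side product (k = 0.00160 L mol⁻¹ s⁻¹, Ea = 63.0 kJ mol⁻¹)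
    (constants at 100 °C)

**Fast and slow.** At 5.84 min this flask's target falls back 7.6 times faster than it goes on, a rapid equilibrium (pre-equilibrium) with a slow leak. At 40.0 min the forward pairing still uses starting material 21 times faster than the path to side product. This flask then holds 9.18% side product and 64% free starting material, less than the 73.5% of the bench count. With that amount, Q for this flask is 3.23 L mol⁻¹, where the bench count read 2.73 L mol⁻¹. Carried by the bench rule to a neighbour flask at 0.25 M, Saturday's 2.73 L mol⁻¹ gives 43.5% target, and at 40 min that neighbour holds 31.6%.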